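## Analysis of the target

Target 20 is a 2,3-dihydro-4H-chromene-4,7(8H)-dione. Ring A (C4a–C5–C6–C7–C8–C8a) is a dearomatised acylphloroglucinol with an sp3 carbon at C8, and ring B (O1–C2–C3–C4–C4a–C8a) is a 2,3-dimethyl-2,3-dihydropyran-4-one fused across C4a=C8a. There are five stereocentres: C2 (R) and C3 (S), adjacent and cis; the quaternary C8 (S), carrying prenyl and lavandulyl; the lavandulyl methine (R); and the benzylic carbon (R) of the C6 side chain. Only C2 and C3 can be set relative to each other; C8, the lavandulyl methine and the benzylic carbon are too far apart for useful induction, so each needs its own source. Sensitive features are three electron-rich alkenes (no hydrogenolysis, no strong acid, no free electrophilic halogen), the C3 centre (alpha to the C4 ketone and part of a beta-alkoxy ketone, so base can epimerise it to trans or open ring B), the tautomeric vinylogous acid, and a carboxylic acid that can lactonise onto O5. The hard points are alkylating C8 rather than C6 or oxygen, closing ring B onto O8a rather than O5, and obtaining the less stable cis-2,3 arrangement. The route rests on one feature: C8 has no hydrogen, so once O5 and O8a are methyl ethers and C7 is the ketone, the double bond C4a=C8a cannot move. With the C4a propionyl group as its silyl enol ether, C8a–C4a–C4–C3 is then a 1-methoxy-3-silyloxy diene whose only possible terminus is C8a.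

## Retrosynthetic reasoning

20 to 19, then 17 + 18. The C6–benzylic bond is cut. C6 is the single nucleophilic carbon of vinylogous acid 17 and cinnamaldehyde 18 is the matching electrophile, so the benzylic centre can be set by a chiral secondary-amine catalyst without any bias from the substrate. The adduct is expected as lactol 19, and oxidation of its aldehyde carbon gives the acid. Placing this last means the acid never needs protection.

17 to 15. The C5 methyl ether and a bromine atom at C6 are put back. The methyl ether is what fixes the double bonds of ring A during ring B formation. The bromine is a blocking group inherited from the dearomatisation. It is removed here because at this stage it sits on a 1,3-diketone enolate, where it is a positive halogen that a mild reductant removes.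

15 to 12 + 13 (key disconnection). C2–C3 and O1–C8a are cut together. This removes ring B and both of its stereocentres in one operation and leaves acetaldehyde 13 and diene 12. The forward reaction must join C3 to the aldehyde carbon with syn topology, choose one aldehyde face, and close oxygen onto C8a with loss of the C8a methoxy group.

12 to 11. The silyl enol ether is traced back to the propionyl ketone; only the propionyl CH2 can be enolised, and the (Z) geometry is needed.

11 to 9 + 10. The C8–prenyl bond is cut, which re-aromatises ring A to phenol 9. In 9 the two oxygens next to the acyl group are already methylated and only the oxygen that becomes the C7 ketone is free, so alkylation on carbon gives the 5,8a-dimethoxy-7-one directly. The bromine on the future C6 closes off the other ortho carbon, so prenyl bromide 10 can only attack carbon at C8. C8 is formed without control and the epimers are separated.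

A shorter-looking order was rejected: alkylate flopropione 1 on carbon with iodide 6, dearomatise with 10, then methylate twice. After dearomatisation the most reactive oxygen is O7, so the wanted 5,8a-dimethyl ether would be the minor isomer. Without a blocking group, 10 would also attack the unsubstituted carbon. And 6 is a beta-branched, non-allylic halide that alkylates phenoxide carbon poorly.

9 to 8, then 4 + 7 (from 6, from 5). The aryl–CH2 bond to the lavandulyl group is cut as an sp2–sp3 cross-coupling between dibromide 4 and alkylzinc 7. The zinc reagent comes from iodide 6 and thus from lavandulol 5, whose stereocentre is not touched. Only one of the two equivalent bromines of 4 is used, and the other becomes the C6 blocking group. Removing the silyl group from 8 gives 9.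

4 to 3 to 2 to 1. Bromination, methylation of the two chelated hydroxyls and silylation of the para hydroxyl lead back to flopropione 1. The para hydroxyl is protected first because it is the most acidic and would otherwise be methylated.

## Alternatives that were turned down

Alternative 1: Ring A is disconnected at C7–C8. Forward, an alkoxide base opens 4-hydroxy-2-pyranone A1 to a diketo ester, and the side-chain methine carbon (already carrying lavandulyl and prenyl) closes onto the ester to give trione A2, an isomer of A1. In its favour, the quaternary carbon is assembled by ordinary enolate alkylation before the ring exists, so there is no competition from C6 or from oxygen and no blocking group; on this point it is stronger than the chosen route. Against it, A2 is only the bare ring. The propionyl group must still be put on C4a, which creates the C8 stereocentre with no control. The two enol oxygens must then be differentiated, and that is the methylation problem the chosen route avoids by methylating at the aromatic stage. The ring closure itself forms a quaternary centre by a reversible Claisen-type step, in competition with reclosure to A1. Ring B and its stereocentres remain to be made, so the sequence is longer. The chosen route offers instead an aromatic precursor with the acyl group and oxygen pattern fixed from the first steps.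

Alternative 2: C4a=C8a is disconnected to the ten-membered triketo lactone A3. Forward, enolisation at C4a, attack on the lactone carbonyl and dehydration would close rings A and B together and give A4, which is the same compound as 17. In its favour, C2 and C3 could come from a reliable acyclic syn-aldol, no methyl ethers need removing, and two rings form in one step; on these points it is as strong as or stronger than the chosen route. Against it, A3 is a medium ring built from a polyketone chain. Its C2 oxygen is beta to the C4 ketone, so enolisation conditions invite elimination and loss of both ring B stereocentres, and C3 can epimerise. If the tetrahedral intermediate at C8a expels O1 instead of water, the chain reopens, and reclosure can then go to O5 as easily as to O8a. Nothing in A3 fixes that regiochemistry. The chosen route fixes it with the methyl ethers and creates C2 and C3 only after the strongly basic steps.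

Alternative 3: Ring A is disconnected at C6–C7 and C4a–C5. Forward, heating cyclobutenone A5 with ynol ether A6 gives a vinylketene, a [2+2] adduct, and after ring opening and six-electron electrocyclisation the dienone A7. In its favour, A7 has the same locked 5,8a-dialkoxy-7-one arrangement as 11 and is reached with no protecting or blocking groups; on that point it is stronger. Against it, A7 lacks the C4a acyl group, and acylation must choose between C4a and C6, both enol-ether beta-carbons. The ketene intermediates carry two pendant alkenes and can undergo intramolecular [2+2] cycloaddition at the temperatures needed. A5 needs its own multi-step synthesis from a doubly branched acid, and C8 is again formed without control. The chosen route carries the acyl group from the start and needs no ketene chemistry.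

Key step: step 9

Remarks on the chemistry (assumptions):
- (S)-Lavandulol 5 is taken as purchasable in enantiopure form; otherwise the commercial racemate would be resolved by lipase-mediated acylation.
- "Lavandulyl" means (2R)-5-methyl-2-(prop-1-en-2-yl)hex-4-en-1-yl when bonded to carbon; it is the same spatial arrangement as in (S)-5, (S)-6 and (S)-7. "Prenyl" means 3-methylbut-2-en-1-yl. Ring positions are given by the chromene locants of 20 throughout.
- Lactol 19 is drawn closed on O5 as a mixture of anomers; closure on O7 would converge on 20 in the same way.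

## Route

Step 1
Reactants: 1 flopropione
Product: 2 1-[2,6-dihydroxy-4-(triisopropylsilyloxy)phenyl]propan-1-one
Conditions: iPr3SiCl, imidazole, DMF, 0 °C
Reagents that add atoms: chlorotriisopropylsilane CC(C)[Si](Cl)(C(C)C)C(C)C
Why: Silylation of a phenol; the para hydroxyl is the most acidic and the only one not hydrogen-bonded to the ketone, so it should react first.

Step 2
Reactants: 2 1-[2,6-dihydroxy-4-(triisopropylsilyloxy)phenyl]propan-1-one
Product: 3 1-[2,6-dimethoxy-4-(triisopropylsilyloxy)phenyl]propan-1-one
Conditions: MeI, K2CO3, acetone, 55 °C
Reagents that add atoms: iodomethane CI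
Why: Williamson O-methylation of the two chelated phenols; the bulky silyl ether should survive anhydrous carbonate, and this fixes the future O5 and O8a as methyl ethers while ring A is still aromatic.

Step 3
Reactants: 3 1-[2,6-dimethoxy-4-(triisopropylsilyloxy)phenyl]propan-1-one
Product: 4 1-[3,5-dibromo-2,6-dimethoxy-4-(triisopropylsilyloxy)phenyl]propan-1-one
Conditions: N-bromosuccinimide (2.1 equiv), MeCN, 0 °C to rt
Reagents that add atoms: N-bromosuccinimide O=C1CCC(=O)N1Br
Why: Electrophilic aromatic bromination; the two remaining ring positions are equivalent and each is activated by three oxygen substituents, and no alkene is present yet.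

Step 4
Reactants: 5 (S)-lavandulol
Product: 6 (S)-lavandulyl iodide
Conditions: PPh3, I2, imidazole, CH2Cl2, 0 °C to rt
Reagents that add atoms: iodine II
Why: Appel-type iodination of a primary alcohol; the stereocentre is beta to the reacting carbon and is not involved.

Step 5
Reactants: 6 (S)-lavandulyl iodide; 4 1-[3,5-dibromo-2,6-dimethoxy-4-(triisopropylsilyloxy)phenyl]propan-1-one
Product: 8 1-[3-bromo-5-lavandulyl-2,6-dimethoxy-4-(triisopropylsilyloxy)phenyl]propan-1-one, via (S)-lavandulylzinc iodide 7 (not isolated)
Conditions: Zn dust, LiCl, THF, 40 °C; then 4 (excess), Pd(OAc)2 (cat.), SPhos (cat.), THF, 50 °C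
Reagents that add atoms: none
Why: Zinc insertion into the primary iodide followed by Negishi coupling; alkylzinc reagents tolerate the ketone, and a bulky biarylphosphine is the standard answer to di-ortho-substituted aryl bromides. Using 4 in excess should favour single coupling, and the bromine that remains is the C6 blocking group.

Step 6
Reactants: 8 1-[3-bromo-5-lavandulyl-2,6-dimethoxy-4-(triisopropylsilyloxy)phenyl]propan-1-one
Product: 9 1-(3-bromo-4-hydroxy-5-lavandulyl-2,6-dimethoxyphenyl)propan-1-one
Conditions: Bu4NF, THF, 0 °C; aqueous NH4Cl
Reagents that add atoms: none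
Why: Fluoride cleavage of an aryl silyl ether; the conditions are neutral, which matters because acid would cyclise the free phenol onto the neighbouring isopropenyl group.

Step 7
Reactants: 9 1-(3-bromo-4-hydroxy-5-lavandulyl-2,6-dimethoxyphenyl)propan-1-one; 10 prenyl bromide
Product: 11 (6S)-2-bromo-6-lavandulyl-3,5-dimethoxy-6-prenyl-4-propanoylcyclohexa-2,4-dien-1-one
Conditions: NaH, toluene, 0 °C; then 10, rt; preparative HPLC separation of the C8 epimers
Reagents that add atoms: none
Why: Alkylative dearomatisation of a 2,6-disubstituted phenoxide; a sodium phenoxide in a non-polar medium favours attack through the ortho carbon. Of the two ortho carbons the alkyl-bearing one is the more electron-rich and the other is blocked by bromine, and the product cannot re-aromatise. C8 is not controlled, so both epimers are expected in similar amounts; the (S)-epimer is carried on, and the bromine atom should allow assignment by crystallography.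

Step 8
Reactants: 11 (6S)-2-bromo-6-lavandulyl-3,5-dimethoxy-6-prenyl-4-propanoylcyclohexa-2,4-dien-1-one
Product: 12 (6S)-2-bromo-6-lavandulyl-3,5-dimethoxy-6-prenyl-4-[(1Z)-1-(trimethylsilyloxy)prop-1-en-1-yl]cyclohexa-2,4-dien-1-one
Conditions: LiN(SiMe3)2, Me3SiCl, THF, −78 °C; non-aqueous work-up
Reagents that add atoms: chlorotrimethylsilane C[Si](C)(C)Cl
Why: Kinetic enolisation with in situ silylation; the propionyl CH2 is the only enolisable position, and an ethyl ketone with a bulky group on the other side of the carbonyl gives the (Z) enolate, as aryl ethyl ketones do.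

Step 9
Reactants: 12 (6S)-2-bromo-6-lavandulyl-3,5-dimethoxy-6-prenyl-4-[(1Z)-1-(trimethylsilyloxy)prop-1-en-1-yl]cyclohexa-2,4-dien-1-one; 13 acetaldehyde
Product: 15 (2R,3S,8S)-6-bromo-8-lavandulyl-5-methoxy-2,3-dimethyl-8-prenyl-2,3-dihydro-4H-chromene-4,7(8H)-dione, via silylated syn-aldol adduct 14 (not isolated)
Conditions: Ti(OiPr)4 (20 mol%), (S)-BINOL (40 mol%), 4 Å molecular sieves, CH2Cl2, −20 °C; then CF3CO2H, CH2Cl2, 0 °C
Reagents that add atoms: none
Why: This is the formal hetero-[4+2] reaction of a 1-methoxy-3-silyloxy diene (C8a=C4a–C4=C3) with an aldehyde bound to a BINOL-derived tetravalent-titanium Lewis acid, the established route to 2,3-dihydropyran-4-ones. On this twisted, fully substituted diene the C2–C3 bond should form first in a Mukaiyama-type step and give 14; CF3CO2H then removes the silyl group, the C2 oxygen adds to C8a, and the C8a methoxy group leaves, restoring C4a=C8a. Ring B therefore closes by [4+2] annulation, with its second bond formed in a 6-endo-trig addition–elimination. C2 is set by the ligand: (S)-BINOL is chosen so that the Si face of the aldehyde is attacked, the mirror image of the Re-face preference usual for (R)-BINOL–titanium catalysts with simple aldehydes, and this sense would be confirmed on a model ketone. C3 follows from the (Z) enol ether geometry in a closed, cycloaddition-like transition structure (aldehyde methyl endo, oxygen on titanium), which gives the syn aldol and hence the cis-2,3 ring; open transition structures lead to trans, so boron trifluoride-type promoters are excluded. The regioselectivity needed is closure on C8a and not on C5. It is secured because the methyl ethers and the quaternary C8 hold the double bond at C4a=C8a, so the positive charge that develops after C–C bond formation lies on C4 and C8a, and C5 is outside that allyl system. The C6 bromine and the C8 centre are spectators.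

Step 10
Reactants: 15 (2R,3S,8S)-6-bromo-8-lavandulyl-5-methoxy-2,3-dimethyl-8-prenyl-2,3-dihydro-4H-chromene-4,7(8H)-dione
Product: 17 (2R,3S,8S)-5-hydroxy-8-lavandulyl-2,3-dimethyl-8-prenyl-2,3-dihydro-4H-chromene-4,7(8H)-dione, via lithium enolate of the 6-bromo vinylogous acid 16 (not isolated)
Conditions: LiCl, DMF, 80 °C; then NaHSO3, AcOH, H2O/THF, 0 °C
Reagents that add atoms: none
Why: Chloride demethylates the vinylogous methyl ester by SN2 attack at methyl; the leaving group is the enolate of a 2-bromo-1,3-diketone, so moderate heating should suffice and the weakly basic medium should spare C3. In 16 the bromine is a positive halogen, and hydrogensulfite reduces it during acidification before it can reach the alkenes.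

Step 11
Reactants: 17 (2R,3S,8S)-5-hydroxy-8-lavandulyl-2,3-dimethyl-8-prenyl-2,3-dihydro-4H-chromene-4,7(8H)-dione; 18 (E)-cinnamaldehyde
Product: 19 O5-lactol of the (3R)-3-phenylpropanal adduct at C6 (both anomers)
Conditions: (R)-α,α-diphenylprolinol trimethylsilyl ether (20 mol%), PhCO2H (20 mol%), CH2Cl2, rt
Reagents that add atoms: none
Why: Iminium-catalysed Michael addition of a cyclic 1,3-dicarbonyl to an enal, which gives hemiacetals of this type. The bulky group of the (R)-catalyst shields one face of the (E)-iminium ion, and by the usual model the nucleophile then adds to give the (R) benzylic centre. The catalyst is remote from C8 and should override any substrate bias.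

Step 12
Reactants: 19 O5-lactol of the (3R)-3-phenylpropanal adduct at C6 (both anomers)
Product: 20 (3R)-3-[(2R,3S,8S)-5-hydroxy-8-lavandulyl-2,3-dimethyl-4,7-dioxo-8-prenyl-3,4,7,8-tetrahydro-2H-chromen-6-yl]-3-phenylpropanoic acid
Conditions: NaClO2, NaH2PO4, 2-methyl-2-butene (large excess), t-BuOH/H2O, 0 °C to rt
Reagents that add atoms: sodium chlorite [Na+].[O-]Cl=O
Why: Pinnick oxidation of the aldehyde in equilibrium with the lactol; the enol is a good leaving group, so ring opening is easy. The buffered conditions leave C3 alone, and the alkene scavenger takes up hypochlorous acid before it reaches the three alkenes or the enol.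

## Compound list

1 | flopropione, 1-(2,4,6-trihydroxyphenyl)propan-1-one | CCC(=O)c1c(O)cc(O)cc1O | starting material
2 | 1-[2,6-dihydroxy-4-(triisopropylsilyloxy)phenyl]propan-1-one | CCC(=O)c1c(O)cc(O[Si](C(C)C)(C(C)C)C(C)C)cc1O | intermediate
3 | 1-[2,6-dimethoxy-4-(triisopropylsilyloxy)phenyl]propan-1-one | CCC(=O)c1c(OC)cc(O[Si](C(C)C)(C(C)C)C(C)C)cc1OC | intermediate
4 | 1-[3,5-dibromo-2,6-dimethoxy-4-(triisopropylsilyloxy)phenyl]propan-1-one | CCC(=O)c1c(OC)c(Br)c(O[Si](C(C)C)(C(C)C)C(C)C)c(Br)c1OC | intermediate
5 | (S)-lavandulol, (2S)-5-methyl-2-(prop-1-en-2-yl)hex-4-en-1-ol | C=C(C)[C@H](CC=C(C)C)CO | starting material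
6 | (S)-lavandulyl iodide, (2S)-1-iodo-5-methyl-2-(prop-1-en-2-yl)hex-4-ene | C=C(C)[C@H](CC=C(C)C)CI | intermediate
7 | (S)-lavandulylzinc iodide | C=C(C)[C@H](CC=C(C)C)C[Zn]I | intermediate (not isolated)
8 | 1-[3-bromo-5-lavandulyl-2,6-dimethoxy-4-(triisopropylsilyloxy)phenyl]propan-1-one | C=C(C)[C@H](CC=C(C)C)Cc1c(OC)c(C(=O)CC)c(OC)c(Br)c1O[Si](C(C)C)(C(C)C)C(C)C | intermediate
9 | 1-(3-bromo-4-hydroxy-5-lavandulyl-2,6-dimethoxyphenyl)propan-1-one | C=C(C)[C@H](CC=C(C)C)Cc1c(OC)c(C(=O)CC)c(OC)c(Br)c1O | intermediate
10 | prenyl bromide, 1-bromo-3-methylbut-2-ene | CC(C)=CCBr | starting material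
11 | (6S)-2-bromo-6-lavandulyl-3,5-dimethoxy-6-prenyl-4-propanoylcyclohexa-2,4-dien-1-one | C=C(C)[C@H](CC=C(C)C)C[C@]1(CC=C(C)C)C(=O)C(Br)=C(OC)C(C(=O)CC)=C1OC | intermediate
12 | (6S)-2-bromo-6-lavandulyl-3,5-dimethoxy-6-prenyl-4-[(1Z)-1-(trimethylsilyloxy)prop-1-en-1-yl]cyclohexa-2,4-dien-1-one | C=C(C)[C@H](CC=C(C)C)C[C@]1(CC=C(C)C)C(=O)C(Br)=C(OC)C(/C(O[Si](C)(C)C)=C/C)=C1OC | intermediate
13 | acetaldehyde | CC=O | starting material
14 | (6S)-2-bromo-6-lavandulyl-3,5-dimethoxy-4-[(2S,3R)-2-methyl-3-(trimethylsilyloxy)butanoyl]-6-prenylcyclohexa-2,4-dien-1-one | C=C(C)[C@H](CC=C(C)C)C[C@]1(CC=C(C)C)C(=O)C(Br)=C(OC)C(C(=O)[C@@H](C)[C@@H](C)O[Si](C)(C)C)=C1OC | intermediate (not isolated)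
15 | (2R,3S,8S)-6-bromo-8-lavandulyl-5-methoxy-2,3-dimethyl-8-prenyl-2,3-dihydro-4H-chromene-4,7(8H)-dione | C=C(C)[C@H](CC=C(C)C)C[C@]1(CC=C(C)C)C(=O)C(Br)=C(OC)C2=C1O[C@H](C)[C@H](C)C2=O | intermediate
16 | lithium enolate of (2R,3S,8S)-6-bromo-5-hydroxy-8-lavandulyl-2,3-dimethyl-8-prenyl-2,3-dihydro-4H-chromene-4,7(8H)-dione | C=C(C)[C@H](CC=C(C)C)C[C@]1(CC=C(C)C)C(=O)C(Br)=C([O-])C2=C1O[C@H](C)[C@H](C)C2=O.[Li+] | intermediate (not isolated)
17 | (2R,3S,8S)-5-hydroxy-8-lavandulyl-2,3-dimethyl-8-prenyl-2,3-dihydro-4H-chromene-4,7(8H)-dione | C=C(C)[C@H](CC=C(C)C)C[C@]1(CC=C(C)C)C(=O)C=C(O)C2=C1O[C@H](C)[C@H](C)C2=O | intermediate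
18 | (E)-cinnamaldehyde | O=C/C=C/c1ccccc1 | starting material
19 | O5-lactol of the C6 Michael adduct: 2-hydroxy-4-phenyl-3,4-dihydro-2H-pyran ring fused at C5–C6 of 17, benzylic carbon R, anomeric carbon unassigned | C=C(C)[C@H](CC=C(C)C)C[C@]1(CC=C(C)C)C(=O)C3=C(OC(O)C[C@@H]3c3ccccc3)C2=C1O[C@H](C)[C@H](C)C2=O | intermediate
20 | (3R)-3-[(2R,3S,8S)-5-hydroxy-8-lavandulyl-2,3-dimethyl-4,7-dioxo-8-prenyl-3,4,7,8-tetrahydro-2H-chromen-6-yl]-3-phenylpropanoic acid | C=C(C)[C@H](CC=C(C)C)C[C@]1(CC=C(C)C)C(=O)C([C@H](CC(=O)O)c2ccccc2)=C(O)C2=C1O[C@H](C)[C@H](C)C2=O | target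

## Step count and least certain steps

Total: 12 steps. Longest linear sequence: 11 steps (1 to 20 through steps 1, 2, 3, 5 to 12); the lavandulyl branch (steps 4 and 5) joins at 8.

Step 9 (key step). The most likely failures are (a) loss of the syn preference through an open transition structure, which would give the trans-2,3 ring, (b) slow addition of the crowded enol silane, so that acetaldehyde self-condenses or the silyl group is lost and 11 returns, and (c) weak catalyst control of the aldehyde face. Fallback: starting from ketone 11, form the (Z) boron enolate with diisopinocampheylboron triflate and iPr2NEt (the pinene enantiomer chosen for the 2S,3R adduct) and add 13. A closed chair transition structure makes this aldol syn by design, and it gives the free syn-aldol F1. Treatment of F1 with CF3CO2H closes ring B by the same addition–elimination at C8a, and the route is rejoined at 15.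

Step 5. The risks are coupling at both bromines, hydrodebromination, and slow transmetalation at a carbon flanked by methoxy and silyloxy groups. Fallback: alkylate the polyanion of 1 (NaOMe, MeOH) on carbon with iodide 6 to give 3-lavandulylflopropione F2. Allylate the para hydroxyl (allyl bromide, K2CO3) to give allyl ether F3, methylate the two chelated hydroxyls (MeI, K2CO3) to give dimethyl ether F4, and remove the allyl group with Pd(PPh3)4 and morpholine to give phenol F5. Bromination of F5 with N-bromosuccinimide at the one free ring position, ortho to the hydroxyl, rejoins the route at 9.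

Step 7. The risks are alkylation on oxygen instead of carbon and attack at the bromine-bearing carbon; in addition C8 is formed without control, so about half of the material is the unwanted epimer. Fallback for the C/O problem: from 9, make the tertiary propargyl ether F6 (2-methylbut-3-yn-2-yl methyl carbonate, CuCl2 catalyst, DBU) and semi-hydrogenate it over lead-poisoned Pd/CaCO3 to the 1,1-dimethylallyl ether F7. Heating F7 in toluene should give 11 by aromatic Claisen rearrangement: the shift delivers a normal prenyl group to an ortho carbon, and the crowded tertiary ether and the non-enolisable dienone should favour the carbon bearing the lavandulyl group. The route is rejoined at 11.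

Step 10. The risks are epimerisation at C3 or reversible opening of ring B in warm DMF, and transfer of bromine to an alkene if acidification runs ahead of reduction. Fallback: move the deprotection in front of ring B formation. From 11, LiCl in DMF followed by NaHSO3 should cleave the C5 methyl ether selectively (its leaving group is the bromo-diketone enolate) and remove the bromine, giving vinylogous acid F8. Double silylation (LiN(SiMe3)2, Me3SiCl) gives bis-silyl diene F9, which keeps C4a=C8a(OMe) as the diene terminus. The step 9 conditions with 13 and the CF3CO2H work-up then deliver 17 directly, where the route is rejoined.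

Step 11. The risks are poor facial control or no reaction at the crowded C6, and deactivation of the amine by the acidic substrate. Fallback: from 17, use an acceptor already at the carboxylic oxidation level. Addition to 1-cinnamoyl-3,5-dimethylpyrazole with Ni(ClO4)2·6H2O, the bis(4-phenyloxazolinyl)dibenzofuran ligand and 2,2,6,6-tetramethylpiperidine expels the pyrazole and gives the enol lactone F10. Hydrolysis of F10 with LiOH at 0 °C rejoins the route at 20. This also removes the chlorite oxidation of step 12, in which chlorination of the enol or the alkenes is the main hazard.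

## Further compounds

F1 | step 9 | (6S)-2-bromo-4-[(2S,3R)-3-hydroxy-2-methylbutanoyl]-6-lavandulyl-3,5-dimethoxy-6-prenylcyclohexa-2,4-dien-1-one | C=C(C)[C@H](CC=C(C)C)C[C@]1(CC=C(C)C)C(=O)C(Br)=C(OC)C(C(=O)[C@@H](C)[C@@H](C)O)=C1OC
F2 | step 5 | 1-(2,4,6-trihydroxy-3-lavandulylphenyl)propan-1-one | C=C(C)[C@H](CC=C(C)C)Cc1c(O)cc(O)c(C(=O)CC)c1O
F3 | step 5 | 1-[4-(allyloxy)-2,6-dihydroxy-3-lavandulylphenyl]propan-1-one | C=C(C)[C@H](CC=C(C)C)Cc1c(OCC=C)cc(O)c(C(=O)CC)c1O
F4 | step 5 | 1-[4-(allyloxy)-3-lavandulyl-2,6-dimethoxyphenyl]propan-1-one | C=C(C)[C@H](CC=C(C)C)Cc1c(OCC=C)cc(OC)c(C(=O)CC)c1OC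
F5 | step 5 | 1-(4-hydroxy-3-lavandulyl-2,6-dimethoxyphenyl)propan-1-one | C=C(C)[C@H](CC=C(C)C)Cc1c(O)cc(OC)c(C(=O)CC)c1OC
F6 | step 7 | 1-[3-bromo-5-lavandulyl-2,6-dimethoxy-4-(2-methylbut-3-yn-2-yloxy)phenyl]propan-1-one | C=C(C)[C@H](CC=C(C)C)Cc1c(OC)c(C(=O)CC)c(OC)c(Br)c1OC(C)(C)C#C
F7 | step 7 | 1-[3-bromo-5-lavandulyl-2,6-dimethoxy-4-(2-methylbut-3-en-2-yloxy)phenyl]propan-1-one | C=C(C)[C@H](CC=C(C)C)Cc1c(OC)c(C(=O)CC)c(OC)c(Br)c1OC(C)(C)C=C
F8 | step 10 | (6S)-3-hydroxy-6-lavandulyl-5-methoxy-6-prenyl-4-propanoylcyclohexa-2,4-dien-1-one | C=C(C)[C@H](CC=C(C)C)C[C@]1(CC=C(C)C)C(=O)C=C(O)C(C(=O)CC)=C1OC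
F9 | step 10 | (6S)-6-lavandulyl-5-methoxy-6-prenyl-3-(trimethylsilyloxy)-4-[(1Z)-1-(trimethylsilyloxy)prop-1-en-1-yl]cyclohexa-2,4-dien-1-one | C=C(C)[C@H](CC=C(C)C)C[C@]1(CC=C(C)C)C(=O)C=C(O[Si](C)(C)C)C(/C(O[Si](C)(C)C)=C/C)=C1OC
F10 | step 11 | enol lactone of 20 closed on O5: (4R)-4-phenyl-3,4-dihydro-2H-pyran-2-one ring fused at C5–C6 of 17 | C=C(C)[C@H](CC=C(C)C)C[C@]1(CC=C(C)C)C(=O)C3=C(OC(=O)C[C@@H]3c3ccccc3)C2=C1O[C@H](C)[C@H](C)C2=O
A1 | alternative 1 | 4-hydroxy-6-[1-lavandulyl-4-methylpent-3-en-1-yl]-2H-pyran-2-one (side-chain methine unassigned) | C=C(C)[C@H](CC=C(C)C)CC(CC=C(C)C)c1cc(O)cc(=O)o1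
A2 | alternative 1 | 2-lavandulyl-2-prenylcyclohexane-1,3,5-trione | C=C(C)[C@H](CC=C(C)C)CC1(CC=C(C)C)C(=O)CC(=O)CC1=O
A3 | alternative 2 | 3-lavandulyl-9,10-dimethyl-3-prenyloxecane-2,4,6,8-tetrone (ten-membered triketo lactone) | C=C(C)[C@H](CC=C(C)C)C[C@]1(CC=C(C)C)C(=O)CC(=O)CC(=O)[C@@H](C)[C@@H](C)OC1=O
A4 | alternative 2 | (2R,3S,8S)-5-hydroxy-8-lavandulyl-2,3-dimethyl-8-prenyl-2,3-dihydro-4H-chromene-4,7(8H)-dione (same as 17) | C=C(C)[C@H](CC=C(C)C)C[C@]1(CC=C(C)C)C(=O)C=C(O)C2=C1O[C@H](C)[C@H](C)C2=O
A5 | alternative 3 | 3-ethoxy-4-lavandulyl-4-prenylcyclobut-2-en-1-one | C=C(C)[C@H](CC=C(C)C)CC1(CC=C(C)C)C(=O)C=C1OCC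
A6 | alternative 3 | ethoxyethyne | C#COCC
A7 | alternative 3 | 3,5-diethoxy-6-lavandulyl-6-prenylcyclohexa-2,4-dien-1-one | C=C(C)[C@H](CC=C(C)C)CC1(CC=C(C)C)C(=O)C=C(OCC)C=C1OCC
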